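Ring A (the benzene ring of the chromene) is cut into a symmetric ketone and a malonyl unit. C8a with O1 is the former ketone carbon, its α-carbons C4a and C8 each already carry a five-carbon isoprenoid chain, and C5–C6–C7 is the three-carbon diacyl piece. A single annulation of the silyl enol ether of 1,3-diprenylacetone with malonyl dichloride should form C4a–C5 and C8–C7, close ring A and give 2,4-diprenylphloroglucinol with both prenyl groups on carbon and C6 unsubstituted. Aroylation at C6 and closure of the pyran ring from O1 onto one prenyl group then finish the target.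

Key step: step 3

Assumptions and remarks on the chemistry:
- Atom labels follow the chromene numbering of the target (O1, C2, C3, C4, C4a, C5–C8, C8a).
- Enol ether 4 is drawn as the Z isomer expected from amine/silyl triflate enolisation. The E isomer would converge on the same arene, so the geometry is not purified.
- The target has no stereocentre. Intermediates 6, 15, 18 and 19 are racemic or stereochemically undefined and their SMILES carry no stereo labels.
- Phloroglucinol (Oc1cc(O)cc(O)c1), used only in one fallback, is taken as commercial.

Step 1
Reactants: 1 6-methylhept-5-en-2-one; 2 1-bromo-3-methylbut-2-ene (prenyl bromide)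
Product: 3 2,10-dimethylundeca-2,9-dien-6-one
Conditions: LiN(i-Pr)2, THF, −78 °C; then 2, DMPU, −78 → −20 °C
Reagents that add atoms: none
Why: Kinetic deprotonation removes a methyl proton of 1 and the lithium enolate is alkylated at the primary carbon of the allylic bromide (SN2 enolate alkylation), which should give the symmetric ketone with a prenyl group on each α-carbon.

Step 2
Reactants: 3 2,10-dimethylundeca-2,9-dien-6-one
Product: 4 (Z)-tert-butyl[(2,10-dimethylundeca-2,6,9-trien-6-yl)oxy]dimethylsilane
Conditions: TBSOTf, Et3N, CH2Cl2, 0 °C
Reagents that add atoms: tert-butyldimethylsilyl trifluoromethanesulfonate, CC(C)(C)[Si](C)(C)OS(=O)(=O)C(F)(F)F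
Why: Soft enolisation and O-silylation (silyl enol ether formation) can give only one regioisomer because 3 is symmetric, and the bulky silyl group is chosen to stay on oxygen through the annulation.

Step 3
Reactants: 4 (Z)-tert-butyl[(2,10-dimethylundeca-2,6,9-trien-6-yl)oxy]dimethylsilane; 5 propanedioyl dichloride (malonyl dichloride)
Product: 8 2,4-bis(3-methylbut-2-en-1-yl)benzene-1,3,5-triol (2,4-diprenylphloroglucinol), via acyclic keto acid chloride enol ether 6 (not isolated), via aryl silyl ether 7 (not isolated)
Conditions: Et2O, −20 °C → rt; then aq. KOH, BnEt3NCl, 0 °C (Ar); aq. HCl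
Reagents that add atoms: none
Why: The enol ether π bond attacks one acyl chloride of 5 to form C4a–C5, the O-silyl oxocarbenium ion sheds a proton instead of its bulky silyl group, and acid-mediated equilibration makes the cross-conjugated enol ether 6 on the α′ side available. Its α′ carbon then attacks the second acyl chloride in a 6-(enolendo)-exo-trig closure that forms C8–C7 and ring A, and two enolisations aromatise the ring to silyl ether 7, which the hydroxide work-up cleaves to 8. The closest known reaction type is the Effenberger α,α′-diacylation of enol ethers with malonyl dichloride, most often run on cyclic enol ethers, where it stops at a bicyclic trione, and here applied to an acyclic one so that the trione can aromatise. No stereocentre is formed. The step needs C-acylation to outrun O-acylation to a 4-hydroxy-2-pyranone and needs the acid-sensitive prenyl groups to survive: the tert-butyldimethylsilyl group keeps the ketone oxygen blocked until both C–C bonds exist, the symmetry of the ketone removes any regiochemical choice, and ether at low temperature tempers the HCl released.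

Step 4
Reactants: 8 2,4-bis(3-methylbut-2-en-1-yl)benzene-1,3,5-triol
Product: 9 1,3,5-tris(methoxymethoxy)-2,4-bis(3-methylbut-2-en-1-yl)benzene
Conditions: MOMCl, i-Pr2NEt, n-Bu4NI (cat.), CH2Cl2, 0 → 40 °C
Reagents that add atoms: chloromethyl methyl ether, COCCl
Why: O-Alkylation of all three phenols with the hard chloromethyl ether (Williamson-type etherification) should mask the oxidation-prone triol and install the acetal groups that direct the metalation in step 7.

Step 5
Reactants: 10 4-hydroxybenzoic acid
Product: 12 4-hydroxy-N-methoxy-N-methylbenzamide, via acyl imidazolide 11 (not isolated)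
Conditions: CDI, THF, rt; then MeNHOMe·HCl, rt
Reagents that add atoms: N,O-dimethylhydroxylamine hydrochloride, CNOC.Cl
Why: Carbonyldiimidazole activates the carboxylic acid as acyl imidazolide 11 faster than it touches the phenol, and aminolysis by the amine salt should give the Weinreb amide (amide coupling).

Step 6
Reactants: 12 4-hydroxy-N-methoxy-N-methylbenzamide
Product: 13 N-methoxy-4-(methoxymethoxy)-N-methylbenzamide
Conditions: MOMCl, i-Pr2NEt, CH2Cl2, 0 °C → rt
Reagents that add atoms: chloromethyl methyl ether, COCCl
Why: Phenol O-alkylation (acetal protection) removes the acidic proton that would quench the aryllithium and uses the same protecting group as 9, so that one later operation frees all four hydroxyls.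

Step 7
Reactants: 9 1,3,5-tris(methoxymethoxy)-2,4-bis(3-methylbut-2-en-1-yl)benzene; 13 N-methoxy-4-(methoxymethoxy)-N-methylbenzamide
Product: 16 [4-(methoxymethoxy)phenyl][2,4,6-tris(methoxymethoxy)-3,5-bis(3-methylbut-2-en-1-yl)phenyl]methanone, via aryllithium 14 (not isolated), via tetrahedral lithium adduct 15 (not isolated)
Conditions: n-BuLi, THF, 0 °C; then 13, −78 °C → rt; H2O
Reagents that add atoms: none
Why: Directed ortho-metalation removes the only aromatic proton of 9, which lies between two acetal oxygens (the future C6), and aryllithium 14 adds once to the amide because chelated adduct 15 persists until work-up (Weinreb ketone synthesis), which should give the benzophenone without over-addition.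

Step 8
Reactants: 16 [4-(methoxymethoxy)phenyl][2,4,6-tris(methoxymethoxy)-3,5-bis(3-methylbut-2-en-1-yl)phenyl]methanone
Product: 17 (4-hydroxyphenyl)[2,4,6-trihydroxy-3,5-bis(3-methylbut-2-en-1-yl)phenyl]methanone
Conditions: 3 M aq. HCl, MeOH, 45 °C
Reagents that add atoms: none
Why: Acid-catalysed acetal exchange with methanol should remove all four methoxymethyl groups, the two next to the carbonyl fastest, under dilute, mild conditions that should neither hydrate the prenyl groups nor cyclise them onto the neighbouring phenols (acetal cleavage).

Step 9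
Reactants: 17 (4-hydroxyphenyl)[2,4,6-trihydroxy-3,5-bis(3-methylbut-2-en-1-yl)phenyl]methanone
Product: 20 [5,7-dihydroxy-2,2-dimethyl-8-(3-methylbut-2-en-1-yl)-2H-chromen-6-yl](4-hydroxyphenyl)methanone (vismiaphenone E), via chroman selenide 18 (not isolated), via selenoxide 19 (not isolated)
Conditions: Et3N, PhSeCl, CH2Cl2, −78 °C; then 30% aq. H2O2, pyridine, THF, 0 °C → rt
Reagents that add atoms: none
Why: The amine ionises the most acidic ring hydroxyl, the one para to the carbonyl and flanked by both prenyl groups (the two ortho hydroxyls are held by the carbonyl), and this phenoxide opens the seleniranium ion of either adjacent prenyl group at its tertiary carbon (6-endo selenoetherification) to give 18; oxidation to selenoxide 19 and syn-elimination toward the only β-hydrogens, those at C4, should then give the 2H-chromene (selenoxide elimination), both prenyl groups leading to the same product by symmetry.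

Compound list
1 | 6-methylhept-5-en-2-one | CC(=O)CCC=C(C)C | starting material
2 | 1-bromo-3-methylbut-2-ene (prenyl bromide) | CC(C)=CCBr | starting material
3 | 2,10-dimethylundeca-2,9-dien-6-one | CC(C)=CCCC(=O)CCC=C(C)C | intermediate
4 | (Z)-tert-butyl[(2,10-dimethylundeca-2,6,9-trien-6-yl)oxy]dimethylsilane | CC(C)=CCC/C(O[Si](C)(C)C(C)(C)C)=C/CC=C(C)C | intermediate
5 | propanedioyl dichloride (malonyl dichloride) | O=C(Cl)CC(=O)Cl | starting material
6 | 5-[(tert-butyldimethylsilyl)oxy]-9-methyl-4-(3-methylbut-2-en-1-yl)-3-oxodeca-5,8-dienoyl chloride (racemic, enol ether geometry undefined) | CC(C)=CCC=C(O[Si](C)(C)C(C)(C)C)C(CC=C(C)C)C(=O)CC(=O)Cl | intermediate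
7 | 5-[(tert-butyldimethylsilyl)oxy]-4,6-bis(3-methylbut-2-en-1-yl)benzene-1,3-diol | CC(C)=CCc1c(O)cc(O)c(CC=C(C)C)c1O[Si](C)(C)C(C)(C)C | intermediate
8 | 2,4-bis(3-methylbut-2-en-1-yl)benzene-1,3,5-triol (2,4-diprenylphloroglucinol) | CC(C)=CCc1c(O)cc(O)c(CC=C(C)C)c1O | intermediate
9 | 1,3,5-tris(methoxymethoxy)-2,4-bis(3-methylbut-2-en-1-yl)benzene | COCOc1cc(OCOC)c(CC=C(C)C)c(OCOC)c1CC=C(C)C | intermediate
10 | 4-hydroxybenzoic acid | O=C(O)c1ccc(O)cc1 | starting material
11 | (4-hydroxyphenyl)(1H-imidazol-1-yl)methanone | O=C(c1ccc(O)cc1)n1ccnc1 | intermediate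
12 | 4-hydroxy-N-methoxy-N-methylbenzamide | CON(C)C(=O)c1ccc(O)cc1 | intermediate
13 | N-methoxy-4-(methoxymethoxy)-N-methylbenzamide | CON(C)C(=O)c1ccc(OCOC)cc1 | intermediate
14 | [2,4,6-tris(methoxymethoxy)-3,5-bis(3-methylbut-2-en-1-yl)phenyl]lithium | [Li]c1c(OCOC)c(CC=C(C)C)c(OCOC)c(CC=C(C)C)c1OCOC | intermediate
15 | lithium [methoxy(methyl)amino][4-(methoxymethoxy)phenyl][2,4,6-tris(methoxymethoxy)-3,5-bis(3-methylbut-2-en-1-yl)phenyl]methanolate (racemic) | [Li]OC(N(C)OC)(c1ccc(OCOC)cc1)c1c(OCOC)c(CC=C(C)C)c(OCOC)c(CC=C(C)C)c1OCOC | intermediate
16 | [4-(methoxymethoxy)phenyl][2,4,6-tris(methoxymethoxy)-3,5-bis(3-methylbut-2-en-1-yl)phenyl]methanone | COCOc1ccc(cc1)C(=O)c1c(OCOC)c(CC=C(C)C)c(OCOC)c(CC=C(C)C)c1OCOC | intermediate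
17 | (4-hydroxyphenyl)[2,4,6-trihydroxy-3,5-bis(3-methylbut-2-en-1-yl)phenyl]methanone | CC(C)=CCc1c(O)c(CC=C(C)C)c(O)c(C(=O)c2ccc(O)cc2)c1O | intermediate
18 | [5,7-dihydroxy-2,2-dimethyl-8-(3-methylbut-2-en-1-yl)-3-(phenylselanyl)-3,4-dihydro-2H-chromen-6-yl](4-hydroxyphenyl)methanone (racemic) | CC(C)=CCc1c(O)c(C(=O)c2ccc(O)cc2)c(O)c2c1OC(C)(C)C([Se]c1ccccc1)C2 | intermediate
19 | [3-(benzeneseleninyl)-5,7-dihydroxy-2,2-dimethyl-8-(3-methylbut-2-en-1-yl)-3,4-dihydro-2H-chromen-6-yl](4-hydroxyphenyl)methanone (mixture of diastereomers) | CC(C)=CCc1c(O)c(C(=O)c2ccc(O)cc2)c(O)c2c1OC(C)(C)C([Se](=O)c1ccccc1)C2 | intermediate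
20 | [5,7-dihydroxy-2,2-dimethyl-8-(3-methylbut-2-en-1-yl)-2H-chromen-6-yl](4-hydroxyphenyl)methanone (vismiaphenone E) | CC(C)=CCc1c(O)c(C(=O)c2ccc(O)cc2)c(O)c2c1OC(C)(C)C=C2 | target

Total step count: 9. Longest linear sequence: 7 (steps 1, 2, 3, 4, 7, 8, 9); steps 5 and 6 are the side branch to amide 13.

Steps most likely to fail

1. Step 3. The silyl group may be lost early, so that the second acylation takes place on oxygen and the chain lactonises to a 4-hydroxy-2-pyranone. The HCl released may also add to the prenyl double bonds or cyclise them onto the new phenols. The fallback builds the arene the other way round, acyl group first, by known chemistry. It sets out from 10: Friedel–Crafts acylation of phloroglucinol with 10 (ZnCl2, POCl3, 70 °C) should give (4-hydroxyphenyl)(2,4,6-trihydroxyphenyl)methanone F1. Double C-prenylation of F1 with 2 in cold aqueous KOH should then give tetraol 17 after separation from mono- and over-alkylated material. The route is rejoined at 17, so steps 1–8 are bypassed.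

2. Step 9. The selenium electrophile may be diverted into closure of the five-membered ring, into addition at the second prenyl group, or into attack on the carbon atoms of the phenoxide. The fallback replaces electrophilic cycloetherification by dehydrogenation and sets out from 17. DDQ (1 equiv, toluene, rt → 60 °C) abstracts hydride from a benzylic CH2 to give an ortho-quinone methide, which closes by oxa-6π-electrocyclisation directly to 20. No new isolable compound arises (F0). Closure onto a carbonyl-bound oxygen then competes, so the angular isomer would have to be removed by chromatography.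

3. Step 7. n-BuLi may remove a benzylic–allylic proton of a prenyl CH2 group (lateral metalation) instead of, or besides, the ring proton, so that the amide is attacked from the side chain. The fallback fixes the site by halogen–metal exchange and sets out from 9. Bromination of the single aromatic C–H with NBS (MeCN, −30 °C) should give 2-bromo-1,3,5-tris(methoxymethoxy)-4,6-bis(3-methylbut-2-en-1-yl)benzene F2. Exchange with n-BuLi (THF, −78 °C) gives aryllithium 14 regiospecifically, and the route continues from 14 with amide 13 to 16 as in step 7.

Further compounds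
F1 | step 3 | (4-hydroxyphenyl)(2,4,6-trihydroxyphenyl)methanone | O=C(c1ccc(O)cc1)c1c(O)cc(O)cc1O
F0 | step 9 | none | none
F2 | step 7 | 2-bromo-1,3,5-tris(methoxymethoxy)-4,6-bis(3-methylbut-2-en-1-yl)benzene | COCOc1c(Br)c(OCOC)c(CC=C(C)C)c(OCOC)c1CC=C(C)C
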